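**Plan**

- Retrosynthetic cuts: C12–C13 (B-alkyl Suzuki–Miyaura coupling), C11=C12 (methylenation), C9–C11 (enolate alkoxymethylation), C8–C17 (methyl addition), the second C4 methyl (cyclopropane), the ring A bond C4–C5 (key step), then C2–C3 and the C10 methyl of an aromatic precursor.
- Enabling feature: in ring B the oxygens on C6 and C8 flank C7 and are both 1,3 (meta) to the quaternary C10, which is the substitution pattern of 3,5-dimethoxybenzoic acid. Its Birch methylation product has a mirror plane through C7 and C10, so the enol ether alkenes C5=C6 and C9=C8 are enantiotopic.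
- Forward order: ring B is the reduced arene; the C1–C4 tether ending in a 2-bromoalkene is attached at C10; ring A closes by an asymmetric Heck cyclisation; ring B is then adjusted and the C11–C16 chain is joined last.
- Stereochemistry: C10 from the BINAP-controlled choice of alkene; C9 from convex-face alkylation of the cis-fused enolate; C5 by equilibration next to the C6 ketone; C7/C8 by epoxidation anti to the axial C10 methyl; C6 by dissolving-metal reduction to the equatorial alcohol; 13E from syn-stannylcupration and a stereoretentive coupling.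

Key step: step 6

Remark on numbering: labdane numbering is used for all bicyclic compounds (ring A = C1–C5 and C10, ring B = C5–C10, C11 on C9, C17 on C8, C20 = methyl on C10); "syn" and "anti" mean the same or the opposite ring face as the C10 methyl. The target is methyl (5R,6R,8S,9S,10R,13E)-6,8-dihydroxylabd-13-en-15-oate: trans-decalin, 6-OH and 8-OH anti (equatorial), C8 methyl syn (axial), C9 chain syn (equatorial).

Remark on the ligand: the BINAP enantiomer is chosen to select the enantiotopic alkene that gives the C10 configuration of the target.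

**Route**

Step 1
Reactants: 1 3,5-dimethoxybenzoic acid
Product: 2 3,5-dimethoxy-1-methylcyclohexa-2,5-diene-1-carboxylic acid
Conditions: Li, NH3(l)/THF, −78 °C; MeI, −78 °C; NH4Cl; work-up at pH 5, 0 °C
Reagents that add atoms: iodomethane, CI
Why: Birch reductive alkylation, in which the arene is reduced to the carboxylate-stabilised cyclohexadienyl dianion and methylated at the ipso carbon (C10) to give the 2,5-diene with a mirror plane through C7 and C10, so no stereocentre is formed.

Step 2
Reactants: 2 3,5-dimethoxy-1-methylcyclohexa-2,5-diene-1-carboxylic acid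
Product: 3 (3,5-dimethoxy-1-methylcyclohexa-2,5-dien-1-yl)methanol
Conditions: LiAlH4, THF, 0 °C to reflux; aq. NaOH work-up
Reagents that add atoms: none
Why: LiAlH4 reduction of a carboxylic acid to the primary alcohol, with a basic work-up that spares the two acid-labile enol ethers.

Step 3
Reactants: 3 (3,5-dimethoxy-1-methylcyclohexa-2,5-dien-1-yl)methanol
Product: 4 3,5-dimethoxy-1-methylcyclohexa-2,5-diene-1-carbaldehyde
Conditions: Pr4N[RuO4] (5 mol %), N-methylmorpholine N-oxide, 4 Å molecular sieves, CH2Cl2, rt
Reagents that add atoms: none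
Why: Ley–Griffith oxidation under neutral conditions stops at the aldehyde, which has no α-hydrogen and therefore cannot enolise.

Step 4
Reactants: 4 3,5-dimethoxy-1-methylcyclohexa-2,5-diene-1-carbaldehyde
Product: 5 3-ethenyl-1,5-dimethoxy-3-methylcyclohexa-1,4-diene
Conditions: Ph3PCH3Br, KOtBu, THF, 0 °C to rt
Reagents that add atoms: methyltriphenylphosphonium bromide, C[P+](c1ccccc1)(c1ccccc1)c1ccccc1.[Br-]
Why: Wittig methylenation of a non-enolisable aldehyde gives the vinyl group that becomes C1–C2 of the tether.

Step 5
Reactants: 5 3-ethenyl-1,5-dimethoxy-3-methylcyclohexa-1,4-diene; 6 2,3-dibromoprop-1-ene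
Product: 8 3-(4-bromopent-4-en-1-yl)-1,5-dimethoxy-3-methylcyclohexa-1,4-diene, via alkylzirconocene chloride 7 (not isolated)
Conditions: Cp2Zr(H)Cl, THF, rt; then 6, CuBr·SMe2 (10 mol %), 0 °C to rt
Reagents that add atoms: none
Why: Hydrozirconation places zirconium on the terminal carbon of the only monosubstituted alkene (the trisubstituted enol ethers are inert and the neopentyl-type alkylzirconium has no β-hydrogen), and copper-catalysed allylic substitution (SN2 and SN2' give the same product) then adds the 2-bromoallyl unit while the vinylic C–Br bond stays intact.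

Step 6
Reactants: 8 3-(4-bromopent-4-en-1-yl)-1,5-dimethoxy-3-methylcyclohexa-1,4-diene
Product: 9 cis-fused 2,4-dimethoxy-8a-methyl-5-methylidene-4a,5,6,7,8,8a-hexahydronaphthalene (labdane positions: 6,8-dimethoxy-6,8-diene, C4 methylidene, H5 syn, C10 as in the target)
Conditions: Pd(OAc)2 (10 mol %), BINAP (20 mol %, the enantiomer that delivers the drawn C10 configuration), Ag3PO4, N-methylpyrrolidone, 60 °C
Reagents that add atoms: none
Why: Pd(OAc)2 is reduced by the diphosphine to zerovalent palladium, which inserts into the alkenyl C–Br bond, and Ag3PO4 removes bromide so that a cationic alkenylpalladium keeps both phosphorus atoms bound while it coordinates one of the two ring alkenes. The closest known reaction type is the asymmetric intramolecular Mizoroki–Heck desymmetrisation of prochiral 3,3-disubstituted cyclohexa-1,4-dienes to cis-decalins, applied here to a diene whose alkenes are methyl enol ethers. Ring A closes by 6-exo-trig syn-carbopalladation of C5=C6 (new C4–C5 bond; the 7-endo mode is geometrically disfavoured), which leaves palladium on the methoxy-bearing C6. C10 becomes stereogenic through the ligand-controlled choice between the enantiotopic alkenes C5=C6 and C9=C8, and C5 is set by the tether, which can deliver C4 only to the ring face it occupies, giving the cis ring fusion. The step needs enantiotopic-group selection (secured by the chelated cationic pathway), a single direction of β-hydride loss (only a C7 hydrogen is syn to palladium because H5 lies on the opposite face, so the conjugated 6,8-dienol ether results) and survival of the enol ethers (the phosphate keeps the medium basic). Re-addition of palladium hydride, which could move the diene, is suppressed by the silver salt.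

Step 7
Reactants: 9 cis-fused 6,8-dimethoxy-6,8-diene
Product: 10 cis-fused 4-methoxy-8a-methyl-5-methylidene-4a,5,6,7,8,8a-hexahydronaphthalen-2(1H)-one (6-methoxy-6-en-8-one, H5 syn)
Conditions: 0.1 M aq. oxalic acid, THF, 0 °C, short contact; NaHCO3
Reagents that add atoms: water, O
Why: Kinetic enol ether hydrolysis, in which protonation at the diene terminus C9 gives a 6,8-dimethoxyallyl cation, water adds 1,2 at the neighbouring and less hindered C8, and loss of methanol gives the vinylogous ester, which is far less basic than the dienol ether and should not react further under these conditions.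

Step 8
Reactants: 10 cis-fused 6-methoxy-4-methylidene-6-en-8-one
Product: 11 cis-fused 6-methoxy-6-en-8-one with a spiro-cyclopropane at C4
Conditions: Et2Zn, CF3CO2H, CH2I2, CH2Cl2, 0 °C to rt
Reagents that add atoms: diiodomethane, ICI
Why: Simmons–Smith cyclopropanation, in which the electrophilic zinc carbenoid adds to the isolated 1,1-disubstituted alkene while the carbonyl-conjugated enol ether alkene is deactivated, making C4 quaternary (no stereocentre) before a C6 ketone with an acidic C5–H is unveiled.

Step 9
Reactants: 11 cis-fused 6-methoxy-6-en-8-one with a spiro-cyclopropane at C4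
Product: 13 9-(benzyloxymethyl) derivative of 11 with the CH2OBn group syn, via lithium dienolate 12 (not isolated)
Conditions: LiN(i-Pr)2, THF, −78 °C; BnOCH2Cl, −78 to −40 °C
Reagents that add atoms: benzyl chloromethyl ether, ClCOCc1ccccc1
Why: Stork–Danheiser alkylation, i.e. kinetic deprotonation of the vinylogous ester at the α'-methylene C9 and C-alkylation by the reactive chloromethyl ether, in which the electrophile should enter on the convex face of the cis-fused bicycle, anti to the ring A methylene C1, so that C11 ends up syn to the C10 methyl.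

Step 10
Reactants: 13 9-(benzyloxymethyl)-6-methoxy-6-en-8-one
Product: 15 cis-fused 9-(benzyloxymethyl)-8-methyl-7-en-6-one with the C4 spiro-cyclopropane, via tertiary allylic alcohol 14 (not isolated)
Conditions: MeLi, CeCl3, THF, −78 to 0 °C; then 1 M HCl, THF, 0 °C
Reagents that add atoms: methyllithium, [Li]C; water, O
Why: Stork–Danheiser carbonyl transposition, in which the weakly basic organocerium adds 1,2 to the C8 carbonyl and dilute acid hydrolyses the enol ether with loss of the allylic hydroxyl to give the 8-methyl-7-en-6-one, leaving C9 and the benzyl ether untouched.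

Step 11
Reactants: 15 cis-fused 9-(benzyloxymethyl)-8-methyl-7-en-6-one
Product: 17 trans-fused 7,8-epoxy-6-ketone with the epoxide anti, via trans-fused enone 16 (not isolated)
Conditions: NaOH (aq), MeOH, rt; then 30% H2O2, 0 °C to rt
Reagents that add atoms: hydrogen peroxide, OO
Why: Base first equilibrates C5 through the cross-conjugated enolate to the more stable trans-fused decalone (H5 anti), and Weitz–Scheffer epoxidation then delivers hydroperoxide to C8 on the face anti to the axial C10 methyl, so that ring closure sets C7 and C8 with the oxygen anti and the C8 methyl syn.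

Step 12
Reactants: 17 trans-fused 7,8-epoxy-6-ketone
Product: 18 trans-fused 9-(benzyloxymethyl)-8-hydroxy-8-methyl-6-ketone (8-OH anti)
Conditions: SmI2, THF/MeOH, −90 °C
Reagents that add atoms: none
Why: SmI2 reduction of an α,β-epoxy ketone, in which electron transfer to the ketone cleaves the C7–O bond and protonation of the samarium enolate gives the aldol-type 8-hydroxy ketone with the C8 configuration unchanged.

Step 13
Reactants: 18 trans-fused 8-hydroxy-6-ketone
Product: 19 trans-fused 6,8,11-triol with the C4 spiro-cyclopropane (6-OH and 8-OH anti)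
Conditions: Li, NH3(l), THF, EtOH, −78 to −33 °C; NH4Cl
Reagents that add atoms: none
Why: Dissolving-metal reduction of the hindered ketone gives the thermodynamically favoured equatorial C6 alcohol (anti; the axial epimer, which hydride reagents would give, would be syn-axial to the C10 and C8 methyls), and the benzyl ether is cleaved in the same operation.

Step 14
Reactants: 19 6,8,11-triol with the C4 spiro-cyclopropane
Product: 20 (1R,2S,4R,4aR,8aR)-1-(hydroxymethyl)-2,5,5,8a-tetramethyldecahydronaphthalene-2,4-diol
Conditions: H2 (4 atm), PtO2, AcOH, rt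
Reagents that add atoms: none
Why: Catalytic hydrogenolysis of the spiro-cyclopropane cleaves the least hindered CH2–CH2 bond and leaves the geminal dimethyl group at C4 without touching a stereocentre.

Step 15
Reactants: 20 (1R,2S,4R,4aR,8aR)-1-(hydroxymethyl)-2,5,5,8a-tetramethyldecahydronaphthalene-2,4-diol
Product: 21 (1S,2S,4R,4aR,8aR)-2,4-dihydroxy-2,5,5,8a-tetramethyldecahydronaphthalene-1-carbaldehyde
Conditions: TEMPO (10 mol %), PhI(OAc)2, CH2Cl2, rt
Reagents that add atoms: none
Why: Oxoammonium (TEMPO) oxidation is selective for the primary C11 alcohol over the hindered secondary and the tertiary alcohol and gives the β-hydroxy aldehyde without base.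

Step 16
Reactants: 21 (1S,2S,4R,4aR,8aR)-2,4-dihydroxy-2,5,5,8a-tetramethyldecahydronaphthalene-1-carbaldehyde
Product: 22 (1S,2S,4R,4aR,8aR)-1-ethenyl-2,5,5,8a-tetramethyldecahydronaphthalene-2,4-diol
Conditions: Ph3PCH3Br, KOtBu (excess ylide), THF, −78 to 0 °C
Reagents that add atoms: methyltriphenylphosphonium bromide, C[P+](c1ccccc1)(c1ccccc1)c1ccccc1.[Br-]
Why: Wittig methylenation of the aldehyde at low temperature, where olefination should outpace retro-aldol cleavage of the β-alkoxide, with the C9 configuration (equatorial C11) retained.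

Step 17
Reactants: 23 methyl but-2-ynoate
Product: 24 methyl (2E)-3-(trimethylstannyl)but-2-enoate
Conditions: Me3SnSnMe3, MeLi, THF, −20 °C; CuBr·SMe2, −78 °C; then 23, MeOH, −78 °C
Reagents that add atoms: hexamethylditin, C[Sn](C)(C)[Sn](C)(C)C
Why: Syn-stannylcupration of the ynoate under kinetic control (methanol present at −78 °C) places tin on C3 and hydrogen on C2 on the same side, which gives the E-stannane.

Step 18
Reactants: 24 methyl (2E)-3-(trimethylstannyl)but-2-enoate
Product: 25 methyl (2E)-3-iodobut-2-enoate
Conditions: I2, CH2Cl2, 0 °C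
Reagents that add atoms: iodine, II
Why: Iododestannylation of an alkenylstannane proceeds with retention of the double-bond geometry.

Step 19
Reactants: 22 (1S,2S,4R,4aR,8aR)-1-ethenyl-2,5,5,8a-tetramethyldecahydronaphthalene-2,4-diol; 25 methyl (2E)-3-iodobut-2-enoate
Product: 27 methyl (2E)-5-[(1S,2S,4R,4aR,8aR)-2,4-dihydroxy-2,5,5,8a-tetramethyldecahydronaphthalen-1-yl]-3-methylpent-2-enoate, via B-alkyl-9-BBN borane 26 (not isolated)
Conditions: 9-BBN (excess), THF, 0 °C to rt; then 25, PdCl2(dppf) (5 mol %), K3PO4 (aq), DMF, rt
Reagents that add atoms: none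
Why: Anti-Markovnikov hydroboration of the monosubstituted alkene with 9-BBN followed by B-alkyl Suzuki–Miyaura coupling, which forms C12–C13 with retention of the E geometry of the iodoalkene and tolerates the free hydroxyls and the ester.

**Compound list**

1 | 3,5-dimethoxybenzoic acid | COc1cc(OC)cc(c1)C(=O)O | starting material
2 | 3,5-dimethoxy-1-methylcyclohexa-2,5-diene-1-carboxylic acid | COC1=CC(C)(C(=O)O)C=C(OC)C1 | intermediate
3 | (3,5-dimethoxy-1-methylcyclohexa-2,5-dien-1-yl)methanol | COC1=CC(C)(CO)C=C(OC)C1 | intermediate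
4 | 3,5-dimethoxy-1-methylcyclohexa-2,5-diene-1-carbaldehyde | COC1=CC(C)(C=O)C=C(OC)C1 | intermediate
5 | 3-ethenyl-1,5-dimethoxy-3-methylcyclohexa-1,4-diene | COC1=CC(C)(C=C)C=C(OC)C1 | intermediate
6 | 2,3-dibromoprop-1-ene | BrCC(Br)=C | starting material
7 | [2-(3,5-dimethoxy-1-methylcyclohexa-2,5-dien-1-yl)ethyl]zirconocene chloride | COC1=CC(C)(CC[Zr](Cl)(C2C=CC=C2)C2C=CC=C2)C=C(OC)C1 | intermediate (not isolated)
8 | 3-(4-bromopent-4-en-1-yl)-1,5-dimethoxy-3-methylcyclohexa-1,4-diene (achiral Heck precursor) | COC1=CC(C)(CCCC(Br)=C)C=C(OC)C1 | intermediate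
9 | cis-fused 2,4-dimethoxy-8a-methyl-5-methylidene-4a,5,6,7,8,8a-hexahydronaphthalene (H5 syn) | COC1=C[C@]2(C)CCCC(=C)[C@@H]2C(OC)=C1 | intermediate
10 | cis-fused 4-methoxy-8a-methyl-5-methylidene-4a,5,6,7,8,8a-hexahydronaphthalen-2(1H)-one (6-methoxy-6-en-8-one) | O=C1C[C@]2(C)CCCC(=C)[C@@H]2C(OC)=C1 | intermediate
11 | cis-fused 6-methoxy-6-en-8-one with spiro-cyclopropane at C4 | O=C1C[C@]2(C)CCCC3(CC3)[C@@H]2C(OC)=C1 | intermediate
12 | lithium dienolate of 11 (C8–OLi, C8=C9) | [Li]OC1=C[C@]2(C)CCCC3(CC3)[C@@H]2C(OC)=C1 | intermediate (not isolated)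
13 | 9-(benzyloxymethyl) derivative of 11, CH2OBn syn, H5 syn | O=C1[C@@H](COCc3ccccc3)[C@]2(C)CCCC4(CC4)[C@@H]2C(OC)=C1 | intermediate
14 | 8-hydroxy-8-methyl-6-methoxy-6-ene from methyl addition to 13 (C8 epimers) | O(Cc1ccccc1)C[C@H]1[C@]2(C)CCCC3(CC3)[C@@H]2C(OC)=CC1(C)O | intermediate (not isolated)
15 | cis-fused 9-(benzyloxymethyl)-8-methyl-7-en-6-one, C4 spiro-cyclopropane, H5 syn | O(Cc1ccccc1)C[C@H]1[C@]2(C)CCCC3(CC3)[C@@H]2C(=O)C=C1C | intermediate
16 | trans-fused 9-(benzyloxymethyl)-8-methyl-7-en-6-one, H5 anti | O(Cc1ccccc1)C[C@H]1[C@]2(C)CCCC3(CC3)[C@H]2C(=O)C=C1C | intermediate (not isolated)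
17 | trans-fused 7,8-epoxy-6-ketone, epoxide anti, C8 methyl syn | O(Cc1ccccc1)C[C@H]1[C@]2(C)CCCC3(CC3)[C@H]2C(=O)[C@@H]4O[C@@]41C | intermediate
18 | trans-fused 9-(benzyloxymethyl)-8-hydroxy-8-methyl-6-ketone, 8-OH anti | O(Cc1ccccc1)C[C@H]1[C@]2(C)CCCC3(CC3)[C@H]2C(=O)C[C@]1(C)O | intermediate
19 | trans-fused 6,8,11-triol with spiro-cyclopropane at C4, 6-OH and 8-OH anti | OC[C@H]1[C@]2(C)CCCC3(CC3)[C@H]2[C@H](O)C[C@]1(C)O | intermediate
20 | (1R,2S,4R,4aR,8aR)-1-(hydroxymethyl)-2,5,5,8a-tetramethyldecahydronaphthalene-2,4-diol | OC[C@H]1[C@]2(C)CCCC(C)(C)[C@H]2[C@H](O)C[C@]1(C)O | intermediate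
21 | (1S,2S,4R,4aR,8aR)-2,4-dihydroxy-2,5,5,8a-tetramethyldecahydronaphthalene-1-carbaldehyde | O=C[C@H]1[C@]2(C)CCCC(C)(C)[C@H]2[C@H](O)C[C@]1(C)O | intermediate
22 | (1S,2S,4R,4aR,8aR)-1-ethenyl-2,5,5,8a-tetramethyldecahydronaphthalene-2,4-diol | C=C[C@H]1[C@]2(C)CCCC(C)(C)[C@H]2[C@H](O)C[C@]1(C)O | intermediate
23 | methyl but-2-ynoate | CC#CC(=O)OC | starting material
24 | methyl (2E)-3-(trimethylstannyl)but-2-enoate | COC(=O)/C=C(\C)[Sn](C)(C)C | intermediate
25 | methyl (2E)-3-iodobut-2-enoate | COC(=O)/C=C(\C)I | intermediate
26 | 9-{2-[(1S,2S,4R,4aR,8aR)-2,4-dihydroxy-2,5,5,8a-tetramethyldecahydronaphthalen-1-yl]ethyl}-9-borabicyclo[3.3.1]nonane | B1(CC[C@H]2[C@]3(C)CCCC(C)(C)[C@H]3[C@H](O)C[C@]2(C)O)C2CCCC1CCC2 | intermediate (not isolated)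
27 | methyl (2E)-5-[(1S,2S,4R,4aR,8aR)-2,4-dihydroxy-2,5,5,8a-tetramethyldecahydronaphthalen-1-yl]-3-methylpent-2-enoate | COC(=O)/C=C(\C)CC[C@H]1[C@]2(C)CCCC(C)(C)[C@H]2[C@H](O)C[C@]1(C)O | target

**Totals and risks**

Total step count: 19. Longest linear sequence: 17 (steps 1–16 and 19); steps 17–18 make the iodoenoate.

Steps most likely to fail:

1. Step 6 (Heck cyclisation). The electron-rich, trisubstituted enol ether alkene may insert slowly, so that a neutral bromide-bound pathway with partial phosphine dissociation, weak discrimination between the enantiotopic alkenes, or re-addition of palladium hydride with migration of the diene can compete. The fallback changes the leaving group to triflate, so that the cationic pathway runs without a silver salt. It sets out from 8: bromine–lithium exchange (t-BuLi, −78 °C), trapping with B(OMe)3 and oxidation with NaBO3 should give 5-(3,5-dimethoxy-1-methylcyclohexa-2,5-dien-1-yl)pentan-2-one F1. Kinetic enolisation at the methyl group (KN(SiMe3)2, −78 °C) and O-sulfonylation with PhNTf2 give 5-(3,5-dimethoxy-1-methylcyclohexa-2,5-dien-1-yl)pent-1-en-2-yl trifluoromethanesulfonate F2. Cyclisation with Pd(OAc)2, BINAP (whichever enantiomer gives the drawn configuration) and K2CO3 in toluene then comes back to the route at 9.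

2. Step 7 (regioselective hydrolysis). Water may add to the C6 end of the 6,8-dimethoxyallyl cation, or hydrolysis may run on to the dione, so that the methoxy group stays on C8 and the later methyl addition would go to the wrong carbon. The fallback does not depend on which oxygen is released first and sets out from 9. Exhaustive hydrolysis (1 M HCl, THF, rt) gives the cis-fused 8a-methyl-5-methylidene-octahydronaphthalene-2,4-dione F3. Its dianion (LiN(i-Pr)2, 2.2 equiv, THF/DMPU) is alkylated at the less hindered terminal carbon C9 with BnOCH2Cl to give the 9-(benzyloxymethyl)-6,8-dione F4. O-Sulfonylation at the less hindered C8 oxygen (Tf2O, 2,6-lutidine) gives the 9-(benzyloxymethyl)-8-(trifluoromethanesulfonyloxy)-7-en-6-one F5; the C6 oxygen is shielded by the ring-fusion methine and the in-plane C4 methylidene. Addition–elimination with Me2CuLi gives the cis-fused 9-(benzyloxymethyl)-8-methyl-4-methylidene-7-en-6-one F6, and Simmons–Smith cyclopropanation of its isolated alkene comes back to the route at 15.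

3. Step 9 (alkylation at C9). The enolate carbon is neopentyl-like, so O-alkylation by the hard chloromethyl ether or incomplete conversion may compete with C-alkylation, and facial control may be incomplete. The fallback replaces the lithium enolate by an isolated silyl dienol ether and a Lewis-acid-mediated (Mukaiyama-type) alkoxymethylation. It sets out from 11: LiN(i-Pr)2 and Me3SiCl give the 8-(trimethylsilyloxy)-6-methoxy-6,8-diene F7, and treatment with BnOCH2Cl and ZnBr2 (cat.) in CH2Cl2 at −78 °C comes back to the route at 13. If the anti epimer at C9 forms, it can be equilibrated next to the C8 carbonyl with a mild amine base before step 10.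

Further compounds
F1 | step 6 | 5-(3,5-dimethoxy-1-methylcyclohexa-2,5-dien-1-yl)pentan-2-one | COC1=CC(C)(CCCC(C)=O)C=C(OC)C1
F2 | step 6 | 5-(3,5-dimethoxy-1-methylcyclohexa-2,5-dien-1-yl)pent-1-en-2-yl trifluoromethanesulfonate | COC1=CC(C)(CCCC(=C)OS(=O)(=O)C(F)(F)F)C=C(OC)C1
F3 | step 7 | cis-fused 8a-methyl-5-methylidene-octahydronaphthalene-2,4-dione (6,8-dione, H5 syn) | O=C1C[C@]2(C)CCCC(=C)[C@@H]2C(=O)C1
F4 | step 7 | cis-fused 9-(benzyloxymethyl)-4-methylidene-6,8-dione, CH2OBn syn | O=C1[C@@H](COCc3ccccc3)[C@]2(C)CCCC(=C)[C@@H]2C(=O)C1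
F5 | step 7 | cis-fused 9-(benzyloxymethyl)-4-methylidene-8-(trifluoromethanesulfonyloxy)-7-en-6-one | O=C1C=C(OS(=O)(=O)C(F)(F)F)[C@@H](COCc3ccccc3)[C@]2(C)CCCC(=C)[C@@H]21
F6 | step 7 | cis-fused 9-(benzyloxymethyl)-8-methyl-4-methylidene-7-en-6-one | O(Cc1ccccc1)C[C@H]1[C@]2(C)CCCC(=C)[C@@H]2C(=O)C=C1C
F7 | step 9 | cis-fused 8-(trimethylsilyloxy)-6-methoxy-6,8-diene with spiro-cyclopropane at C4 | C[Si](C)(C)OC1=C[C@]2(C)CCCC3(CC3)[C@@H]2C(OC)=C1
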